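**Retrosynthetic overview**

1. The target flavonol comes from its 5-O-benzyl ether by hydrogenolysis; that ether comes from a flavan-3,4-diol by oxidation of both carbinols and enolisation of the 3,4-dione; the diol comes from OsO4 dihydroxylation of the C3=C4 alkene of a 2-aryl-2H-chromene.
2. Key disconnection C4–C4a: the chromene arises from an aryl 1-arylpropargyl ether by a propargyl Claisen shift, a 1,5-hydrogen shift and an oxa-6π ring closure. Ring C is the only ring made; rings A and B are bought.
3. Feature the plan rests on: in ring A, O1 sits on C8a, whose two ortho carbons are C8 (methoxy-bearing) and C4a (hydrogen-bearing). Only C4a can accept C4 and re-aromatise, and the resulting C3=C4 alkene is the latent 3-hydroxyl and C4 carbonyl.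
4. The ether comes from a Mitsunobu union of 1-(3,4,5-trimethoxyphenyl)prop-2-yn-1-ol (ethynyl Grignard plus aldehyde) with 3-hydroxy-4,5-dimethoxybenzaldehyde. The formyl group is then converted into the future C5 oxygen (Baeyer–Villiger, methanolysis) and benzylated.

Key step: step 5

Remark: every chiral intermediate of the route is racemic (the SMILES show one enantiomer); the target is achiral, so no configuration has to be carried through.

**Route**

Step 1
Reactants: 1 3,4,5-trimethoxybenzaldehyde; 2 ethynylmagnesium bromide
Product: 3 rac-1-(3,4,5-trimethoxyphenyl)prop-2-yn-1-ol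
Conditions: HC≡CMgBr (1.3 equiv), THF, 0 °C to rt; then sat. aq. NH4Cl
Reagents that add atoms: ethynylmagnesium bromide (compound 2), C#C[Mg]Br
Why: Grignard 1,2-addition of the acetylide carbon to the aldehyde carbonyl is reliable for electron-rich benzaldehydes; the carbinol stereocentre forms without control as a racemate, which is acceptable because this carbon ends as sp2 C2 of the target.

Step 2
Reactants: 3 rac-1-(3,4,5-trimethoxyphenyl)prop-2-yn-1-ol; 4 3-hydroxy-4,5-dimethoxybenzaldehyde
Product: 5 rac-3,4-dimethoxy-5-{[1-(3,4,5-trimethoxyphenyl)prop-2-yn-1-yl]oxy}benzaldehyde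
Conditions: PPh3, DIAD, THF, 0 °C to rt
Reagents that add atoms: none
Why: Mitsunobu etherification: the phenol of 4 (acidified by the meta formyl group) protonates the betaine and then displaces the oxyphosphonium of the secondary propargylic alcohol at carbon with inversion, which has no consequence for racemic material, while the aldehyde and the terminal alkyne are untouched.

Step 3
Reactants: 5 rac-3,4-dimethoxy-5-{[1-(3,4,5-trimethoxyphenyl)prop-2-yn-1-yl]oxy}benzaldehyde
Product: 7 rac-3,4-dimethoxy-5-{[1-(3,4,5-trimethoxyphenyl)prop-2-yn-1-yl]oxy}phenol, via aryl formate 6 (not isolated)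
Conditions: mCPBA, CH2Cl2, 0 °C to rt; aq. NaHCO3 wash; then K2CO3 (cat.), MeOH, rt
Reagents that add atoms: mCPBA (3-chloroperoxybenzoic acid), O=C(OO)c1cccc(Cl)c1
Why: Baeyer–Villiger oxidation of the Dakin type: in the Criegee adduct the electron-rich aryl group (para-methoxy, two meta-alkoxy groups) migrates in preference to hydrogen to give formate 6, which catalytic carbonate in methanol transesterifies to the phenol, the terminal alkyne and the second aryl ring being inert to the peracid at this temperature.

Step 4
Reactants: 7 rac-3,4-dimethoxy-5-{[1-(3,4,5-trimethoxyphenyl)prop-2-yn-1-yl]oxy}phenol; 8 benzyl bromide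
Product: 9 rac-5-(benzyloxy)-1,2-dimethoxy-3-{[1-(3,4,5-trimethoxyphenyl)prop-2-yn-1-yl]oxy}benzene
Conditions: BnBr, K2CO3, DMF, rt
Reagents that add atoms: benzyl bromide (compound 8), BrCc1ccccc1
Why: Williamson ether synthesis: the phenoxide formed with K2CO3 displaces bromide from benzyl bromide by SN2, and the weak base leaves the propargylic ether and the terminal alkyne unisomerised; the benzyl group marks the oxygen that becomes the free 5-hydroxyl.

Step 5
Reactants: 9 rac-5-(benzyloxy)-1,2-dimethoxy-3-{[1-(3,4,5-trimethoxyphenyl)prop-2-yn-1-yl]oxy}benzene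
Product: 13 rac-5-(benzyloxy)-7,8-dimethoxy-2-(3,4,5-trimethoxyphenyl)-2H-chromene, via allenyl dienone 10 (not isolated), via allenylphenol 11 (not isolated), via ortho-quinone methide 12 (not isolated)
Conditions: PhNEt2 (degassed), 180 °C, Ar
Reagents that add atoms: none
Why: Heat drives an aromatic propargyl Claisen [3,3] shift in which the alkyne terminus (future C4) bonds to C4a as O1–C2 breaks, giving allenyl dienone 10, which tautomerises to allenylphenol 11; a 1,5-hydrogen shift from the phenolic oxygen to the central allene carbon then gives ortho-quinone methide 12. Ring C closes by a thermally allowed disrotatory oxa-6π electrocyclisation of 12 (O1 back onto C2, six-membered pyran), so the only net new skeletal bond is C4–C4a. The closest known reaction type is the thermal rearrangement of aryl propargyl ethers to 2H-chromenes in a high-boiling amine, which also accepts an aryl group on the propargylic carbon. C2 is the only stereocentre formed; it arises from planar, achiral 12 and is therefore racemic, which suffices because C2 is sp2 in the target. The selectivity needed is regiochemical, C4a against C8 (and C6 by a further Cope shift): C8 carries methoxy, so a dienone formed there cannot tautomerise and reverts, whereas the C4a dienone carries hydrogen and is drained irreversibly towards 11. The 3,4,5-trimethoxyphenyl group on the propargylic carbon weakens the breaking O1–C2 bond and should let the cascade run below the temperature an unsubstituted propargyl ether needs, while the basic solvent suppresses acid ionisation of the ether and of the chromene.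

Step 6
Reactants: 13 rac-5-(benzyloxy)-7,8-dimethoxy-2-(3,4,5-trimethoxyphenyl)-2H-chromene
Product: 14 rel-(2R,3S,4S)-5-(benzyloxy)-7,8-dimethoxy-2-(3,4,5-trimethoxyphenyl)-3,4-dihydro-2H-chromene-3,4-diol (racemic; 2,3-trans-3,4-cis)
Conditions: OsO4 (2 mol%), NMO, acetone/H2O, rt
Reagents that add atoms: osmium tetroxide, O=[Os](=O)(=O)=O; N-methylmorpholine N-oxide, C[N+]1([O-])CCOCC1; water, O
Why: Catalytic syn-dihydroxylation with OsO4 and NMO: the [3+2] addition of OsO4 to the electron-rich C3=C4 bond takes place on the face anti to the pseudo-equatorial C2 aryl group, which sets the 2,3-trans-3,4-cis relation, although both new stereocentres are erased in step 7 and any diastereomer would serve.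

Step 7
Reactants: 14 rel-(2R,3S,4S)-5-(benzyloxy)-7,8-dimethoxy-2-(3,4,5-trimethoxyphenyl)-3,4-dihydro-2H-chromene-3,4-diol
Product: 17 5-(benzyloxy)-3-hydroxy-7,8-dimethoxy-2-(3,4,5-trimethoxyphenyl)-4H-chromen-4-one, via trans-3-hydroxyflavanone 15 (not isolated), via flavan-3,4-dione 16 (not isolated)
Conditions: IBX (2.5 equiv), DMSO, rt to 40 °C
Reagents that add atoms: none
Why: IBX oxidation of a vicinal diol to the 1,2-dicarbonyl compound without C–C cleavage: the benzylic C4 carbinol should go first to ketol 15, whose C3 carbinol is then oxidised to dione 16, and this enolises at once towards C2 because the resulting 3-hydroxy-4-pyranone is aromatic, which gives the flavonol.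

Step 8
Reactants: 17 5-(benzyloxy)-3-hydroxy-7,8-dimethoxy-2-(3,4,5-trimethoxyphenyl)-4H-chromen-4-one
Product: 18 3,5-dihydroxy-7,8-dimethoxy-2-(3,4,5-trimethoxyphenyl)-4H-chromen-4-one (3,5-dihydroxy-7,8,3',4',5'-pentamethoxyflavone)
Conditions: H2 (1 atm), Pd/C (10% palladium on carbon), EtOAc/MeOH, rt
Reagents that add atoms: none
Why: Catalytic hydrogenolysis of the benzyl aryl ether over palladium frees the 5-hydroxyl, which is hydrogen-bonded to the C4 carbonyl; the C2=C3 bond is part of the aromatic pyranone and, like the five aryl methyl ethers, should not be reduced at one atmosphere and room temperature.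

**Compound list**

1 | 3,4,5-trimethoxybenzaldehyde | COc1cc(C=O)cc(OC)c1OC | starting material
2 | ethynylmagnesium bromide | C#C[Mg]Br | starting material
3 | rac-1-(3,4,5-trimethoxyphenyl)prop-2-yn-1-ol (S enantiomer drawn) | C#C[C@H](O)c1cc(OC)c(OC)c(OC)c1 | intermediate
4 | 3-hydroxy-4,5-dimethoxybenzaldehyde | COc1cc(C=O)cc(O)c1OC | starting material
5 | rac-3,4-dimethoxy-5-{[1-(3,4,5-trimethoxyphenyl)prop-2-yn-1-yl]oxy}benzaldehyde (R enantiomer drawn) | C#C[C@@H](Oc1cc(C=O)cc(OC)c1OC)c1cc(OC)c(OC)c(OC)c1 | intermediate
6 | aryl formate (not isolated): rac-3,4-dimethoxy-5-{[1-(3,4,5-trimethoxyphenyl)prop-2-yn-1-yl]oxy}phenyl formate | C#C[C@@H](Oc1cc(OC=O)cc(OC)c1OC)c1cc(OC)c(OC)c(OC)c1 | intermediate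
7 | rac-3,4-dimethoxy-5-{[1-(3,4,5-trimethoxyphenyl)prop-2-yn-1-yl]oxy}phenol (R enantiomer drawn) | C#C[C@@H](Oc1cc(O)cc(OC)c1OC)c1cc(OC)c(OC)c(OC)c1 | intermediate
8 | benzyl bromide | BrCc1ccccc1 | starting material
9 | rac-5-(benzyloxy)-1,2-dimethoxy-3-{[1-(3,4,5-trimethoxyphenyl)prop-2-yn-1-yl]oxy}benzene (R enantiomer drawn) | C#C[C@@H](Oc1cc(OCc2ccccc2)cc(OC)c1OC)c1cc(OC)c(OC)c(OC)c1 | intermediate
10 | allenyl dienone (not isolated): 5-(benzyloxy)-2,3-dimethoxy-6-[3-(3,4,5-trimethoxyphenyl)propa-1,2-dien-1-yl]cyclohexa-2,4-dien-1-one, transient, configuration at the ring carbon and the allene axis not defined | O=C1C(OC)=C(OC)C=C(OCc2ccccc2)C1C=C=Cc3cc(OC)c(OC)c(OC)c3 | intermediate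
11 | allenylphenol (not isolated): 3-(benzyloxy)-5,6-dimethoxy-2-[3-(3,4,5-trimethoxyphenyl)propa-1,2-dien-1-yl]phenol, racemic allene | Oc1c(OC)c(OC)cc(OCc2ccccc2)c1C=C=Cc3cc(OC)c(OC)c(OC)c3 | intermediate
12 | ortho-quinone methide (not isolated): (6Z)-5-(benzyloxy)-2,3-dimethoxy-6-[3-(3,4,5-trimethoxyphenyl)prop-2-en-1-ylidene]cyclohexa-2,4-dien-1-one, side chain syn to the carbonyl, styrenyl C=C geometry not fixed | O=C1C(OC)=C(OC)C=C(OCc2ccccc2)\C1=C\C=Cc3cc(OC)c(OC)c(OC)c3 | intermediate
13 | rac-5-(benzyloxy)-7,8-dimethoxy-2-(3,4,5-trimethoxyphenyl)-2H-chromene (2S enantiomer drawn) | COc1cc(OCc2ccccc2)c2C=C[C@@H](c3cc(OC)c(OC)c(OC)c3)Oc2c1OC | intermediate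
14 | rel-(2R,3S,4S)-5-(benzyloxy)-7,8-dimethoxy-2-(3,4,5-trimethoxyphenyl)-3,4-dihydro-2H-chromene-3,4-diol (racemic, 2,3-trans-3,4-cis) | COc1cc(OCc2ccccc2)c2[C@H](O)[C@H](O)[C@@H](c3cc(OC)c(OC)c(OC)c3)Oc2c1OC | intermediate
15 | trans-3-hydroxyflavanone (not isolated): rel-(2R,3R)-5-(benzyloxy)-3-hydroxy-7,8-dimethoxy-2-(3,4,5-trimethoxyphenyl)-2,3-dihydro-4H-chromen-4-one, racemic | COc1cc(OCc2ccccc2)c2C(=O)[C@H](O)[C@@H](c3cc(OC)c(OC)c(OC)c3)Oc2c1OC | intermediate
16 | flavan-3,4-dione (not isolated): rac-5-(benzyloxy)-7,8-dimethoxy-2-(3,4,5-trimethoxyphenyl)-2H-chromene-3,4-dione (2R enantiomer drawn) | COc1cc(OCc2ccccc2)c2C(=O)C(=O)[C@@H](c3cc(OC)c(OC)c(OC)c3)Oc2c1OC | intermediate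
17 | 5-(benzyloxy)-3-hydroxy-7,8-dimethoxy-2-(3,4,5-trimethoxyphenyl)-4H-chromen-4-one | COc1cc(OCc2ccccc2)c2c(=O)c(O)c(-c3cc(OC)c(OC)c(OC)c3)oc2c1OC | intermediate
18 | 3,5-dihydroxy-7,8-dimethoxy-2-(3,4,5-trimethoxyphenyl)-4H-chromen-4-one (3,5-dihydroxy-7,8,3',4',5'-pentamethoxyflavone) | COc1cc(O)c2c(=O)c(O)c(-c3cc(OC)c(OC)c(OC)c3)oc2c1OC | target

**Step count**

Total steps: 8. Longest linear sequence: 8 steps (from 1 to 18; 2, 4 and 8 are bought and enter along the way).

**Steps most likely to fail**

Step 5 (key step). The cascade may be diverted in three ways: a shift to the methoxy-bearing C8 followed by a Cope shift to C6 or an intramolecular Diels–Alder reaction of the allenyl dienone; thermal cleavage of the doubly activated benzylic-propargylic C–O bond; or oligomerisation of the quinone methide. The fallback sets out from 9 and replaces the pericyclic pathway by π-acid catalysis: Ph3PAuNTf2 (monovalent gold, catalytic) in CH2Cl2 at rt activates the terminal alkyne, C4a attacks the alkyne terminus in a 6-endo-dig Friedel–Crafts hydroarylation, and protodeauration gives the chromene. No dienone or quinone methide is involved, and of the two carbons ortho to O1 only C4a carries hydrogen, so the same C4–C4a bond is formed. The route is rejoined at 13; no new compound arises (F0).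

Step 7. The double oxidation may fail through cleavage of the C3–C4 glycol bond, through ionisation of the C4 benzylic carbinol (ring A is strongly donating) under the slightly acidic conditions, or through over-oxidation of the product enol. The fallback sets out from 14 and oxidises only one carbinol: MnO2 in CH2Cl2 at rt should convert the benzylic C4 carbinol alone, giving ketol 15, which is isolated this time. I2 with KOAc in AcOH at 100 °C then dehydrogenates 15 across C2–C3 (iodination of the enol, loss of HI), so that the second oxidation takes place at a C–H bond and not at the C3 carbinol. The route is rejoined at 17; no new compound arises (F0).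

Step 2. The oxyphosphonium of the cation-stabilised propargylic alcohol may ionise before the hindered, ortho-methoxy-flanked phenol attacks, which would lead to C-alkylation or to attack at the alkyne terminus with allene formation. The fallback sets out from 3 and replaces the SN2 displacement by a metal-allenylidene substitution. Ac2O, Et3N and DMAP (cat.) in CH2Cl2 give rac-1-(3,4,5-trimethoxyphenyl)prop-2-yn-1-yl acetate F1. F1 and phenol 4 are then treated with Cu(MeCN)4PF6 (monovalent copper, catalytic) and iPr2NEt in THF at 0 °C: the copper acetylide loses acetate to a copper allenylidene, and the phenoxide adds to its propargylic carbon (copper-catalysed propargylic etherification). The route is rejoined at 5.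

**Further compounds**

F0 | step 5 | none | none
F0 | step 7 | none | none
F1 | step 2 | rac-1-(3,4,5-trimethoxyphenyl)prop-2-yn-1-yl acetate (S enantiomer drawn) | C#C[C@H](OC(C)=O)c1cc(OC)c(OC)c(OC)c1
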